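**Plan**
- Cuts: (a) the bond between the tetrasubstituted cycloheptene carbon and the CH2CH2 linker (B-alkyl Suzuki), giving a 6-vinyl decahydro-1-benzoxepine and a hydroazulenyl triflate; (b) in the left half the cyclohexane C6–C7 bond (allylsilane + methyl ketone), then the ring-fusion bond C5a–C9a of the oxepane.
- Enabling feature: C9a (O–CH) and C5a (quaternary, CH3) are vicinal and each carries one cyclohexane carbon (C9, C6) that can be drawn as CO2H and vinyl. That is a γ,δ-unsaturated α-alkoxy acid, the product of an ester-enolate Claisen shift. The oxepane arc O–CMe2–CH(O)–CH2–CH2 already joins the two termini, so the allyl ester is an 11-membered glycolate lactone built on geranyl acetate and the shift is a ring contraction.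
- Left half, forward: geranyl acetate → Shi epoxide → glycolate ether → macrolactone → Claisen ring contraction (oxepane) → side-chain methyl ketone and allylsilane → Sakurai closure (cyclohexane) → inversion at C3 → acetate.
- Right half, forward: (R)-linalool → RCM to the cyclopentenol → directed epoxidation, nitrile-anion opening → exo-methylene ethyl ketone → boron aldol with acrolein → RCM (cycloheptene) → directed hydrogenation → enol triflate; then Suzuki union and desilylation.
- Stereochemistry: C3 from Shi epoxidation (used as a temporary controller, then inverted by oxidation/L-Selectride); C5a/C9a from the chair Claisen; C6/C7 from the chair Sakurai; right half C1 from linalool, C3a by anti epoxide opening, C7 by the Ipc boron aldol, C8a by hydroxyl-directed hydrogenation.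

Key step: step 6

Remark: the silyloxy centre is assumed to sit pseudo-equatorially in the ring-contraction transition state (hence the 6S lactone and the later inversion); (R)-linalool, geranyl acetate and the L-series Shi ketone are taken as commercial.

**Left half**

Step 1
Reactants: 1 geranyl acetate
Product: 2 (2E)-5-[(2S)-3,3-dimethyloxiran-2-yl]-3-methylpent-2-en-1-yl acetate
Conditions: Shi ketone of the L-fructose series (0.3 equiv), Oxone, K2CO3, Bu4NHSO4, MeCN/dimethoxymethane/aq. borate buffer, 0 °C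
Reagents that add atoms: potassium peroxymonosulfate (Oxone), [K+].[O-]S(=O)(=O)OO
Why: Shi asymmetric epoxidation (chiral dioxirane, spiro transition state) should attack only the electron-rich 6,7-alkene, the 2,3-alkene being deactivated by the allylic acetate, and the L-series ketone sets the S epoxide centre.

Step 2
Reactants: 2 (2E)-5-[(2S)-3,3-dimethyloxiran-2-yl]-3-methylpent-2-en-1-yl acetate
Product: 3 methyl 2-{[(3S,6E)-8-acetoxy-3-hydroxy-2,6-dimethyloct-6-en-2-yl]oxy}acetate
Conditions: methyl glycolate (10 equiv), BF3·OEt2 (10 mol %), CH2Cl2, −30 °C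
Reagents that add atoms: methyl glycolate, COC(=O)CO
Why: Acid-catalysed alcoholysis of a trisubstituted epoxide opens the tertiary C–O bond, so the glycolate oxygen ends on the CMe2 carbon while the carbinol centre, whose C–O bond is untouched, keeps its configuration.

Step 3
Reactants: 3 methyl 2-{[(3S,6E)-8-acetoxy-3-hydroxy-2,6-dimethyloct-6-en-2-yl]oxy}acetate
Product: 4 methyl 2-{[(3S,6E)-8-acetoxy-3-(tert-butyldimethylsilyloxy)-2,6-dimethyloct-6-en-2-yl]oxy}acetate
Conditions: t-BuMe2SiOTf, 2,6-lutidine, CH2Cl2, −78 → 0 °C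
Reagents that add atoms: tert-butyldimethylsilyl triflate, CC(C)(C)[Si](C)(C)OS(=O)(=O)C(F)(F)F
Why: Silylation with the silyl triflate protects the hindered secondary carbinol as a base-stable ether, which blocks six-ring lactonisation and later steers the ring contraction.

Step 4
Reactants: 4 methyl 2-{[(3S,6E)-8-acetoxy-3-(tert-butyldimethylsilyloxy)-2,6-dimethyloct-6-en-2-yl]oxy}acetate
Product: 5 2-{[(3S,6E)-3-(tert-butyldimethylsilyloxy)-8-hydroxy-2,6-dimethyloct-6-en-2-yl]oxy}acetic acid
Conditions: LiOH, THF/MeOH/H2O, 23 °C; then aq. HCl to pH 3, 0 °C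
Reagents that add atoms: lithium hydroxide (hydroxide oxygen), [Li+].[OH-]
Why: Saponification cleaves the acetate and the methyl ester together while the silyl ether survives, giving the seco acid.

Step 5
Reactants: 5 2-{[(3S,6E)-3-(tert-butyldimethylsilyloxy)-8-hydroxy-2,6-dimethyloct-6-en-2-yl]oxy}acetic acid
Product: 7 (6S,9E)-6-(tert-butyldimethylsilyloxy)-5,5,9-trimethyl-1,4-dioxacycloundec-9-en-2-one, via mixed anhydride 6 (not isolated)
Conditions: 2,4,6-Cl3C6H2COCl, Et3N, THF, 23 °C; then slow addition to DMAP, toluene (2 mM), 80 °C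
Reagents that add atoms: none
Why: Yamaguchi macrolactonisation, in which the DMAP-activated mixed anhydride is captured by the primary allylic alcohol under high dilution; the (E)-alkene, the ether oxygen and the gem-dimethyl group should ease closure of the 11-membered ring.

Step 6
Reactants: 7 (6S,9E)-6-(tert-butyldimethylsilyloxy)-5,5,9-trimethyl-1,4-dioxacycloundec-9-en-2-one
Product: 10 (2S,3R,6S)-6-(tert-butyldimethylsilyloxy)-3-ethenyl-3,7,7-trimethyloxepane-2-carboxylic acid, via silyl ketene acetal 8 (not isolated), via trimethylsilyl ester 9 (not isolated)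
Conditions: LiN(SiMe3)2 (1.3 equiv), THF, −78 °C; Me3SiCl/Et3N (3 equiv); −78 → 23 °C (40 °C if needed); 1 M HCl
Reagents that add atoms: none
Why: Deprotonation of the α-alkoxy lactone gives the lithium-chelated (Z)-enolate, trapped as silyl ketene acetal 8, whose C3 and the methyl-bearing C9 of the (E)-allyl ester are the ends of a 1,5-diene held in one 11-membered ring, so the [3,3] shift is transannular; the closest known reactions are the Ireland–Claisen ring contractions of macrocyclic allylic lactones to carbocycles and of 6-alkenyl-1,4-dioxan-2-ones to dihydropyrans. The oxepane is closed by this suprafacial [3,3] event, in which the five-atom tether O–CMe2–CH(OSi)–CH2–CH2 bridges the two termini (11 → 7 contraction) and the lactone C–O bond breaks, leaving vinyl and carboxyl outside the new ring. The relative configuration of the quaternary carbon and the ether methine follows from a chair array with both tether ends equatorial, which is the ghost of the later cyclohexane chair: carboxyl and vinyl come out trans, carboxyl cis to methyl, as a trans ring fusion requires. The absolute sense is set by the silyloxy centre, which should take the pseudo-equatorial site of the nascent twist-chair oxepane (gem-dimethyl carbon on the twist axis) and therefore ends cis to the new methyl group. The step needs chair-over-boat and facial selectivity; the first is secured by the (E)-alkene together with the chelate-derived (Z)-ketene acetal (every other geometry or a boat would give the cis-2,3 isomer), the second by the resident silyloxy centre, whose own configuration is corrected in steps 13 and 14.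

Step 7
Reactants: 10 (2S,3R,6S)-6-(tert-butyldimethylsilyloxy)-3-ethenyl-3,7,7-trimethyloxepane-2-carboxylic acid
Product: 11 [(2S,3R,6S)-6-(tert-butyldimethylsilyloxy)-3-ethenyl-3,7,7-trimethyloxepan-2-yl]methanol
Conditions: LiAlH4, THF, 0 → 40 °C
Reagents that add atoms: none
Why: LiAlH4 reduction of the carboxylic acid to the primary alcohol leaves the silyl ether, the vinyl group and both new stereocentres untouched.

Step 8
Reactants: 11 [(2S,3R,6S)-6-(tert-butyldimethylsilyloxy)-3-ethenyl-3,7,7-trimethyloxepan-2-yl]methanol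
Product: 13 (3E)-4-[(2R,3R,6S)-6-(tert-butyldimethylsilyloxy)-3-ethenyl-3,7,7-trimethyloxepan-2-yl]but-3-en-2-one, via aldehyde 12 (not isolated)
Conditions: Dess–Martin periodinane, NaHCO3, CH2Cl2, 23 °C; then Ph3P=CHC(O)CH3, 40 °C
Reagents that add atoms: (acetylmethylene)triphenylphosphorane, CC(=O)C=P(c1ccccc1)(c1ccccc1)c1ccccc1
Why: Dess–Martin oxidation followed in the same flask by a Wittig reaction with the stabilised ylide should give the (E)-enone, the one-pot handling sparing the α-alkoxy aldehyde from epimerisation.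

Step 9
Reactants: 13 (3E)-4-[(2R,3R,6S)-6-(tert-butyldimethylsilyloxy)-3-ethenyl-3,7,7-trimethyloxepan-2-yl]but-3-en-2-one
Product: 14 4-[(2R,3R,6S)-6-(tert-butyldimethylsilyloxy)-3-ethenyl-3,7,7-trimethyloxepan-2-yl]butan-2-one
Conditions: [(Ph3P)CuH]6 (0.4 equiv), benzene, H2O (5 equiv), 23 °C
Reagents that add atoms: none
Why: Conjugate reduction with the copper hydride hexamer saturates only the enone and leaves the isolated vinyl group for the next step.

Step 10
Reactants: 14 4-[(2R,3R,6S)-6-(tert-butyldimethylsilyloxy)-3-ethenyl-3,7,7-trimethyloxepan-2-yl]butan-2-one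
Product: 15 4-{(2R,3R,6S)-6-(tert-butyldimethylsilyloxy)-3,7,7-trimethyl-3-[(1E)-3-(trimethylsilyl)prop-1-en-1-yl]oxepan-2-yl}butan-2-one
Conditions: allyltrimethylsilane (5 equiv), second-generation Hoveyda–Grubbs catalyst (5 mol %), CH2Cl2, 40 °C
Reagents that add atoms: allyltrimethylsilane, C=CC[Si](C)(C)C
Why: Olefin cross-metathesis of the monosubstituted (though neopentyl) vinyl group with excess allylsilane installs the allylsilane, the ketone and ethers being inert to the ruthenium carbene.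

Step 11
Reactants: 15 4-{(2R,3R,6S)-6-(tert-butyldimethylsilyloxy)-3,7,7-trimethyl-3-[(1E)-3-(trimethylsilyl)prop-1-en-1-yl]oxepan-2-yl}butan-2-one
Product: 16 (3S,5aR,6R,7S,9aR)-3-(tert-butyldimethylsilyloxy)-6-ethenyl-2,2,5a,7-tetramethyldecahydro-1-benzoxepin-7-ol
Conditions: TiCl4 (1.1 equiv), CH2Cl2, −78 °C; aq. NaHCO3
Reagents that add atoms: none
Why: Intramolecular Hosomi–Sakurai allylation, in which the γ-carbon of the allylsilane adds to the TiCl4-activated methyl ketone through a six-membered chair with the ketone methyl equatorial (axial would be 1,3-diaxial to the ring-fusion methyl) and the nascent vinyl equatorial, giving the trans-fused ring with axial tertiary hydroxyl.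

Step 12
Reactants: 16 (3S,5aR,6R,7S,9aR)-3-(tert-butyldimethylsilyloxy)-6-ethenyl-2,2,5a,7-tetramethyldecahydro-1-benzoxepin-7-ol
Product: 17 (3S,5aR,6R,7S,9aR)-6-ethenyl-2,2,5a,7-tetramethyldecahydro-1-benzoxepine-3,7-diol
Conditions: Bu4NF, THF, 23 °C
Reagents that add atoms: none
Why: Fluoride-mediated desilylation bares the secondary alcohol whose configuration served only to steer step 6.

Step 13
Reactants: 17 (3S,5aR,6R,7S,9aR)-6-ethenyl-2,2,5a,7-tetramethyldecahydro-1-benzoxepine-3,7-diol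
Product: 18 (5aR,6R,7S,9aR)-6-ethenyl-7-hydroxy-2,2,5a,7-tetramethyloctahydro-1-benzoxepin-3(2H)-one
Conditions: Dess–Martin periodinane, NaHCO3, CH2Cl2, 23 °C
Reagents that add atoms: none
Why: Dess–Martin oxidation converts the secondary alcohol into the ketone while the tertiary alcohol cannot react.

Step 14
Reactants: 18 (5aR,6R,7S,9aR)-6-ethenyl-7-hydroxy-2,2,5a,7-tetramethyloctahydro-1-benzoxepin-3(2H)-one
Product: 19 (3R,5aR,6R,7S,9aR)-6-ethenyl-2,2,5a,7-tetramethyldecahydro-1-benzoxepine-3,7-diol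
Conditions: LiBH(s-Bu)3 (2.5 equiv), THF, −78 °C; H2O
Reagents that add atoms: none
Why: The bulky hydride (L-Selectride reduction) should attack the ketone next to the gem-dimethyl carbon from the equatorial direction, as in 4,4-dimethyl-3-keto steroids, giving the pseudo-axial 3R alcohol trans to the ring-fusion methyl.

Step 15
Reactants: 19 (3R,5aR,6R,7S,9aR)-6-ethenyl-2,2,5a,7-tetramethyldecahydro-1-benzoxepine-3,7-diol
Product: 20 (3R,5aR,6R,7S,9aR)-6-ethenyl-7-hydroxy-2,2,5a,7-tetramethyldecahydro-1-benzoxepin-3-yl acetate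
Conditions: Ac2O, pyridine, DMAP (cat.), CH2Cl2, 23 °C
Reagents that add atoms: acetic anhydride, CC(=O)OC(C)=O
Why: Acetylation should occur only at the secondary hydroxyl, the axial tertiary alcohol with its 1,3-diaxial methyl being unreactive.

**Right half**

Step 16
Reactants: 21 (R)-linalool
Product: 22 (1R)-1-methylcyclopent-2-en-1-ol
Conditions: second-generation Grubbs catalyst (0.5 mol %), CH2Cl2, 40 °C
Reagents that add atoms: none
Why: Ring-closing metathesis of the 1,6-diene expels isobutene and gives the cyclopentenol with the tertiary carbinol centre of linalool unchanged.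

Step 17
Reactants: 22 (1R)-1-methylcyclopent-2-en-1-ol
Product: 23 (1S,2R,5S)-2-methyl-6-oxabicyclo[3.1.0]hexan-2-ol
Conditions: mCPBA, NaHCO3, CH2Cl2, 0 °C
Reagents that add atoms: 3-chloroperoxybenzoic acid, OOC(=O)c1cccc(Cl)c1
Why: Hydroxyl-directed (Henbest) peracid epoxidation delivers oxygen to the alkene face cis to the allylic tertiary hydroxyl.

Step 18
Reactants: 23 (1S,2R,5S)-2-methyl-6-oxabicyclo[3.1.0]hexan-2-ol
Product: 24 triethyl{[(1S,2R,5S)-2-methyl-6-oxabicyclo[3.1.0]hexan-2-yl]oxy}silane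
Conditions: Et3SiOTf, 2,6-lutidine, CH2Cl2, 0 °C
Reagents that add atoms: triethylsilyl triflate, CC[Si](CC)(CC)OS(=O)(=O)C(F)(F)F
Why: Silylation of the tertiary alcohol with the silyl triflate gives a triethylsilyl ether that lasts until the final step.

Step 19
Reactants: 24 triethyl{[(1S,2R,5S)-2-methyl-6-oxabicyclo[3.1.0]hexan-2-yl]oxy}silane
Product: 25 2-[(1S,2S,3R)-2-hydroxy-3-methyl-3-(triethylsilyloxy)cyclopentyl]-2-methylpropanenitrile
Conditions: i-PrCN, LiN(i-Pr)2, THF, −78 °C; then 24, −78 → 50 °C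
Reagents that add atoms: isobutyronitrile, CC(C)C#N
Why: SN2 opening of the epoxide by lithiated isobutyronitrile occurs at the carbon remote from the quaternary centre with inversion, placing the CMe2CN group trans to the epoxide oxygen and leaving a secondary alcohol.

Step 20
Reactants: 25 2-[(1S,2S,3R)-2-hydroxy-3-methyl-3-(triethylsilyloxy)cyclopentyl]-2-methylpropanenitrile
Product: 26 2-methyl-2-[(1S,3R)-3-methyl-2-oxo-3-(triethylsilyloxy)cyclopentyl]propanenitrile
Conditions: Dess–Martin periodinane, NaHCO3, CH2Cl2, 23 °C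
Reagents that add atoms: none
Why: Dess–Martin oxidation of the secondary alcohol under buffered, non-basic conditions keeps the adjacent stereocentre intact.

Step 21
Reactants: 26 2-methyl-2-[(1S,3R)-3-methyl-2-oxo-3-(triethylsilyloxy)cyclopentyl]propanenitrile
Product: 27 2-methyl-2-[(1S,3R)-3-methyl-2-methylidene-3-(triethylsilyloxy)cyclopentyl]propanenitrile
Conditions: Zn, CH2Br2, TiCl4, THF/CH2Cl2, 0 → 23 °C
Reagents that add atoms: dibromomethane, BrCBr
Why: Lombardo methylenation with the non-basic Zn/CH2Br2/TiCl4 reagent converts the hindered ketone into the exocyclic alkene without epimerising the α-centre or touching the nitrile.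

Step 22
Reactants: 27 2-methyl-2-[(1S,3R)-3-methyl-2-methylidene-3-(triethylsilyloxy)cyclopentyl]propanenitrile
Product: 29 2-methyl-2-[(1R,3R)-3-methyl-2-methylidene-3-(triethylsilyloxy)cyclopentyl]pentan-3-one, via ketimine 28 (not isolated)
Conditions: EtLi, Et2O/THF, −78 → 0 °C; then aq. AcOH/NaOAc (pH 4), 23 °C
Reagents that add atoms: ethyllithium, [Li]CC; water, O
Why: Ethyllithium adds once to the non-enolisable tertiary nitrile to give the N-lithio ketimine, which is hydrolysed on work-up to the ethyl ketone (organolithium addition to a nitrile).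

Step 23
Reactants: 29 2-methyl-2-[(1R,3R)-3-methyl-2-methylidene-3-(triethylsilyloxy)cyclopentyl]pentan-3-one
Product: 32 (4S,5R)-5-hydroxy-2,4-dimethyl-2-[(1R,3R)-3-methyl-2-methylidene-3-(triethylsilyloxy)cyclopentyl]hept-6-en-3-one, via boron enolate 30 (not isolated), via boron aldolate 31 (not isolated)
Conditions: (−)-Ipc2BOTf, i-Pr2NEt, CH2Cl2, −78 °C; acrolein, −78 → −20 °C; H2O2, MeOH, pH 7 buffer
Reagents that add atoms: acrolein, C=CC=O
Why: Paterson boron aldol, in which the (Z)-diisopinocampheylboron enolate (formed only on the ethyl side, the other α-carbon being quaternary) adds to acrolein through a Zimmerman–Traxler chair to give the syn aldol, the Ipc antipode being the one that sets the 5R carbinol.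

Step 24
Reactants: 32 (4S,5R)-5-hydroxy-2,4-dimethyl-2-[(1R,3R)-3-methyl-2-methylidene-3-(triethylsilyloxy)cyclopentyl]hept-6-en-3-one
Product: 33 (1R,3aR,6S,7R)-7-hydroxy-1,4,4,6-tetramethyl-1-(triethylsilyloxy)-2,3,3a,4,6,7-hexahydroazulen-5(1H)-one
Conditions: second-generation Grubbs catalyst (10 mol %), toluene (5 mM), 80 °C
Reagents that add atoms: none
Why: Ring-closing metathesis between the vinyl carbinol and the exocyclic methylene closes the seven-membered ring as a trisubstituted alkene with loss of ethene.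

Step 25
Reactants: 33 (1R,3aR,6S,7R)-7-hydroxy-1,4,4,6-tetramethyl-1-(triethylsilyloxy)-2,3,3a,4,6,7-hexahydroazulen-5(1H)-one
Product: 34 (1R,3aR,6S,7R,8aR)-7-hydroxy-1,4,4,6-tetramethyl-1-(triethylsilyloxy)octahydroazulen-5(1H)-one
Conditions: [Ir(cod)(PCy3)(py)]PF6 (10 mol %), H2 (1 atm), CH2Cl2, 23 °C
Reagents that add atoms: none
Why: Hydroxyl-directed hydrogenation with the cationic iridium catalyst delivers hydrogen to the alkene face syn to the allylic hydroxyl, which places the new ring-fusion hydrogen cis to its neighbour (cis-fused hydroazulene).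

Step 26
Reactants: 34 (1R,3aR,6S,7R,8aR)-7-hydroxy-1,4,4,6-tetramethyl-1-(triethylsilyloxy)octahydroazulen-5(1H)-one
Product: 35 (1R,3aR,6S,7R,8aR)-1,4,4,6-tetramethyl-1,7-bis(triethylsilyloxy)octahydroazulen-5(1H)-one
Conditions: Et3SiOTf, 2,6-lutidine, CH2Cl2, −78 °C
Reagents that add atoms: triethylsilyl triflate, CC[Si](CC)(CC)OS(=O)(=O)C(F)(F)F
Why: Silylation of the β-hydroxyl under non-basic conditions avoids retro-aldol cleavage and protects it for the enolisation that follows.

Step 27
Reactants: 35 (1R,3aR,6S,7R,8aR)-1,4,4,6-tetramethyl-1,7-bis(triethylsilyloxy)octahydroazulen-5(1H)-one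
Product: 36 (1R,3aR,7R,8aR)-1,4,4,6-tetramethyl-1,7-bis(triethylsilyloxy)-1,2,3,3a,4,7,8,8a-octahydroazulen-5-yl trifluoromethanesulfonate
Conditions: KN(SiMe3)2, PhNTf2, THF, −78 °C
Reagents that add atoms: N-phenylbis(trifluoromethanesulfonimide), O=S(=O)(N(c1ccccc1)S(=O)(=O)C(F)(F)F)C(F)(F)F
Why: Deprotonation can occur only at the methyl-bearing α-carbon (the other is quaternary), and O-triflation of the cold potassium enolate gives the tetrasubstituted enol triflate, erasing the α-centre as planned.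

**Union**

Step 28
Reactants: 20 (3R,5aR,6R,7S,9aR)-6-ethenyl-7-hydroxy-2,2,5a,7-tetramethyldecahydro-1-benzoxepin-3-yl acetate; 36 (1R,3aR,7R,8aR)-1,4,4,6-tetramethyl-1,7-bis(triethylsilyloxy)-1,2,3,3a,4,7,8,8a-octahydroazulen-5-yl trifluoromethanesulfonate
Product: 38 bis(triethylsilyl) ether of the target, via alkylborane 37 (not isolated)
Conditions: 20, 9-BBN dimer (2.5 equiv), THF, 23 °C; then 36, Pd(dppf)Cl2 (10 mol %), AsPh3, Cs2CO3, DMF/H2O, 40 °C
Reagents that add atoms: none
Why: B-alkyl Suzuki–Miyaura coupling, in which anti-Markovnikov hydroboration of the vinyl group gives the primary alkylborane that transmetalates, after base activation, to the alkenylpalladium species formed by oxidative addition of zerovalent palladium into the enol triflate.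

Step 29
Reactants: 38 bis(triethylsilyl) ether of the target
Product: 39 target, (3R,5aR,6R,7S,9aR)-6-{2-[(1R,3aR,7R,8aR)-1,7-dihydroxy-1,4,4,6-tetramethyl-1,2,3,3a,4,7,8,8a-octahydroazulen-5-yl]ethyl}-7-hydroxy-2,2,5a,7-tetramethyldecahydro-1-benzoxepin-3-yl acetate
Conditions: HF·pyridine, pyridine, THF, 0 → 23 °C
Reagents that add atoms: none
Why: Buffered fluoride desilylation removes both triethylsilyl ethers without disturbing the acetate or the allylic alcohol.

**Compound list**

1 | geranyl acetate | CC(=O)OC/C=C(\C)CCC=C(C)C | starting material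
2 | (2E)-5-[(2S)-3,3-dimethyloxiran-2-yl]-3-methylpent-2-en-1-yl acetate | CC(=O)OC/C=C(\C)CC[C@@H]1OC1(C)C | intermediate
3 | methyl 2-{[(3S,6E)-8-acetoxy-3-hydroxy-2,6-dimethyloct-6-en-2-yl]oxy}acetate | CC(=O)OC/C=C(\C)CC[C@H](O)C(C)(C)OCC(=O)OC | intermediate
4 | methyl 2-{[(3S,6E)-8-acetoxy-3-(tert-butyldimethylsilyloxy)-2,6-dimethyloct-6-en-2-yl]oxy}acetate | CC(=O)OC/C=C(\C)CC[C@H](O[Si](C)(C)C(C)(C)C)C(C)(C)OCC(=O)OC | intermediate
5 | 2-{[(3S,6E)-3-(tert-butyldimethylsilyloxy)-8-hydroxy-2,6-dimethyloct-6-en-2-yl]oxy}acetic acid | OC/C=C(\C)CC[C@H](O[Si](C)(C)C(C)(C)C)C(C)(C)OCC(=O)O | intermediate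
6 | mixed anhydride of 5 with 2,4,6-trichlorobenzoic acid | OC/C=C(\C)CC[C@H](O[Si](C)(C)C(C)(C)C)C(C)(C)OCC(=O)OC(=O)c1c(Cl)cc(Cl)cc1Cl | intermediate
7 | (6S,9E)-6-(tert-butyldimethylsilyloxy)-5,5,9-trimethyl-1,4-dioxacycloundec-9-en-2-one | O=C1COC(C)(C)[C@@H](O[Si](C)(C)C(C)(C)C)CC/C(C)=C/CO1 | intermediate
8 | (2Z,6S,9E)-6-(tert-butyldimethylsilyloxy)-5,5,9-trimethyl-2-(trimethylsilyloxy)-1,4-dioxacycloundeca-2,9-diene | C[Si](C)(C)O/C1=C\OC(C)(C)[C@@H](O[Si](C)(C)C(C)(C)C)CC/C(C)=C/CO1 | intermediate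
9 | trimethylsilyl (2S,3R,6S)-6-(tert-butyldimethylsilyloxy)-3-ethenyl-3,7,7-trimethyloxepane-2-carboxylate | CC(C)(C)[Si](C)(C)O[C@H]1CC[C@](C)(C=C)[C@@H](C(=O)O[Si](C)(C)C)OC1(C)C | intermediate
10 | (2S,3R,6S)-6-(tert-butyldimethylsilyloxy)-3-ethenyl-3,7,7-trimethyloxepane-2-carboxylic acid | CC(C)(C)[Si](C)(C)O[C@H]1CC[C@](C)(C=C)[C@@H](C(=O)O)OC1(C)C | intermediate
11 | [(2S,3R,6S)-6-(tert-butyldimethylsilyloxy)-3-ethenyl-3,7,7-trimethyloxepan-2-yl]methanol | CC(C)(C)[Si](C)(C)O[C@H]1CC[C@](C)(C=C)[C@@H](CO)OC1(C)C | intermediate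
12 | (2S,3R,6S)-6-(tert-butyldimethylsilyloxy)-3-ethenyl-3,7,7-trimethyloxepane-2-carbaldehyde | CC(C)(C)[Si](C)(C)O[C@H]1CC[C@](C)(C=C)[C@@H](C=O)OC1(C)C | intermediate
13 | (3E)-4-[(2R,3R,6S)-6-(tert-butyldimethylsilyloxy)-3-ethenyl-3,7,7-trimethyloxepan-2-yl]but-3-en-2-one | CC(C)(C)[Si](C)(C)O[C@H]1CC[C@](C)(C=C)[C@@H](/C=C/C(C)=O)OC1(C)C | intermediate
14 | 4-[(2R,3R,6S)-6-(tert-butyldimethylsilyloxy)-3-ethenyl-3,7,7-trimethyloxepan-2-yl]butan-2-one | CC(C)(C)[Si](C)(C)O[C@H]1CC[C@](C)(C=C)[C@@H](CCC(C)=O)OC1(C)C | intermediate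
15 | 4-{(2R,3R,6S)-6-(tert-butyldimethylsilyloxy)-3,7,7-trimethyl-3-[(1E)-3-(trimethylsilyl)prop-1-en-1-yl]oxepan-2-yl}butan-2-one | CC(C)(C)[Si](C)(C)O[C@H]1CC[C@](C)(/C=C/C[Si](C)(C)C)[C@@H](CCC(C)=O)OC1(C)C | intermediate
16 | (3S,5aR,6R,7S,9aR)-3-(tert-butyldimethylsilyloxy)-6-ethenyl-2,2,5a,7-tetramethyldecahydro-1-benzoxepin-7-ol | CC(C)(C)[Si](C)(C)O[C@H]1CC[C@]2(C)[C@@H](C=C)[C@@](C)(O)CC[C@H]2OC1(C)C | intermediate
17 | (3S,5aR,6R,7S,9aR)-6-ethenyl-2,2,5a,7-tetramethyldecahydro-1-benzoxepine-3,7-diol | O[C@H]1CC[C@]2(C)[C@@H](C=C)[C@@](C)(O)CC[C@H]2OC1(C)C | intermediate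
18 | (5aR,6R,7S,9aR)-6-ethenyl-7-hydroxy-2,2,5a,7-tetramethyloctahydro-1-benzoxepin-3(2H)-one | O=C1CC[C@]2(C)[C@@H](C=C)[C@@](C)(O)CC[C@H]2OC1(C)C | intermediate
19 | (3R,5aR,6R,7S,9aR)-6-ethenyl-2,2,5a,7-tetramethyldecahydro-1-benzoxepine-3,7-diol | O[C@@H]1CC[C@]2(C)[C@@H](C=C)[C@@](C)(O)CC[C@H]2OC1(C)C | intermediate
20 | (3R,5aR,6R,7S,9aR)-6-ethenyl-7-hydroxy-2,2,5a,7-tetramethyldecahydro-1-benzoxepin-3-yl acetate | CC(=O)O[C@@H]1CC[C@]2(C)[C@@H](C=C)[C@@](C)(O)CC[C@H]2OC1(C)C | intermediate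
21 | (R)-linalool, (3R)-3,7-dimethylocta-1,6-dien-3-ol | C=C[C@](C)(O)CCC=C(C)C | starting material
22 | (1R)-1-methylcyclopent-2-en-1-ol | C[C@]1(O)C=CCC1 | intermediate
23 | (1S,2R,5S)-2-methyl-6-oxabicyclo[3.1.0]hexan-2-ol (epoxide cis to OH) | C[C@@]1(O)CC[C@@H]2O[C@H]12 | intermediate
24 | triethyl{[(1S,2R,5S)-2-methyl-6-oxabicyclo[3.1.0]hexan-2-yl]oxy}silane | CC[Si](CC)(CC)O[C@]1(C)CC[C@@H]2O[C@H]12 | intermediate
25 | 2-[(1S,2S,3R)-2-hydroxy-3-methyl-3-(triethylsilyloxy)cyclopentyl]-2-methylpropanenitrile | CC[Si](CC)(CC)O[C@]1(C)CC[C@@H](C(C)(C)C#N)[C@@H]1O | intermediate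
26 | 2-methyl-2-[(1S,3R)-3-methyl-2-oxo-3-(triethylsilyloxy)cyclopentyl]propanenitrile | CC[Si](CC)(CC)O[C@]1(C)CC[C@@H](C(C)(C)C#N)C1=O | intermediate
27 | 2-methyl-2-[(1S,3R)-3-methyl-2-methylidene-3-(triethylsilyloxy)cyclopentyl]propanenitrile | CC[Si](CC)(CC)O[C@]1(C)CC[C@@H](C(C)(C)C#N)C1=C | intermediate
28 | ketimine from 27 and ethyllithium (3-imino analogue of 29) | CC[Si](CC)(CC)O[C@]1(C)CC[C@@H](C(C)(C)C(=N)CC)C1=C | intermediate
29 | 2-methyl-2-[(1R,3R)-3-methyl-2-methylidene-3-(triethylsilyloxy)cyclopentyl]pentan-3-one | CC[Si](CC)(CC)O[C@]1(C)CC[C@@H](C(C)(C)C(=O)CC)C1=C | intermediate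
30 | (Z)-diisopinocampheylboron enolate of 29 | CC[Si](CC)(CC)O[C@]1(C)CC[C@@H](C(C)(C)/C(OB([C@@H]2C[C@@H]3C[C@H]([C@H]2C)C3(C)C)[C@@H]2C[C@@H]3C[C@H]([C@H]2C)C3(C)C)=C/C)C1=C | intermediate
31 | diisopinocampheylborinate of aldol 32 | CC[Si](CC)(CC)O[C@]1(C)CC[C@@H](C(C)(C)C(=O)[C@@H](C)[C@H](OB([C@@H]2C[C@@H]3C[C@H]([C@H]2C)C3(C)C)[C@@H]2C[C@@H]3C[C@H]([C@H]2C)C3(C)C)C=C)C1=C | intermediate
32 | (4S,5R)-5-hydroxy-2,4-dimethyl-2-[(1R,3R)-3-methyl-2-methylidene-3-(triethylsilyloxy)cyclopentyl]hept-6-en-3-one | CC[Si](CC)(CC)O[C@]1(C)CC[C@@H](C(C)(C)C(=O)[C@@H](C)[C@H](O)C=C)C1=C | intermediate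
33 | (1R,3aR,6S,7R)-7-hydroxy-1,4,4,6-tetramethyl-1-(triethylsilyloxy)-2,3,3a,4,6,7-hexahydroazulen-5(1H)-one | O=C1[C@@H](C)[C@H](O)C=C2[C@@H](CC[C@@]2(C)O[Si](CC)(CC)CC)C1(C)C | intermediate
34 | (1R,3aR,6S,7R,8aR)-7-hydroxy-1,4,4,6-tetramethyl-1-(triethylsilyloxy)octahydroazulen-5(1H)-one | O=C1[C@@H](C)[C@H](O)C[C@@H]2[C@@H](CC[C@@]2(C)O[Si](CC)(CC)CC)C1(C)C | intermediate
35 | (1R,3aR,6S,7R,8aR)-1,4,4,6-tetramethyl-1,7-bis(triethylsilyloxy)octahydroazulen-5(1H)-one | O=C1[C@@H](C)[C@H](O[Si](CC)(CC)CC)C[C@@H]2[C@@H](CC[C@@]2(C)O[Si](CC)(CC)CC)C1(C)C | intermediate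
36 | (1R,3aR,7R,8aR)-1,4,4,6-tetramethyl-1,7-bis(triethylsilyloxy)-1,2,3,3a,4,7,8,8a-octahydroazulen-5-yl trifluoromethanesulfonate | FC(F)(F)S(=O)(=O)OC1=C(C)[C@H](O[Si](CC)(CC)CC)C[C@@H]2[C@@H](CC[C@@]2(C)O[Si](CC)(CC)CC)C1(C)C | intermediate
37 | B-alkyl-9-borabicyclo[3.3.1]nonane from 20 (boron on the terminal carbon of the former vinyl group) | CC(=O)O[C@@H]1CC[C@]2(C)[C@@H](CCB3C4CCCC3CCC4)[C@@](C)(O)CC[C@H]2OC1(C)C | intermediate
38 | target with both hydroazulene hydroxyls as triethylsilyl ethers | CC(=O)O[C@@H]1CC[C@]2(C)[C@@H](CCC3=C(C)[C@H](O[Si](CC)(CC)CC)C[C@@H]4[C@@H](CC[C@@]4(C)O[Si](CC)(CC)CC)C3(C)C)[C@@](C)(O)CC[C@H]2OC1(C)C | intermediate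
39 | target, CNP0157376.1 | CC(=O)O[C@@H]1CC[C@]2(C)[C@@H](CCC3=C(C)[C@H](O)C[C@@H]4[C@@H](CC[C@@]4(C)O)C3(C)C)[C@@](C)(O)CC[C@H]2OC1(C)C | target

**Count and risks**

Total steps: 29. Longest linear sequence: 17 steps (steps 1–15, 28, 29); the right half contributes 12 steps (16–27).

Step 6 (ring contraction). What may go wrong is poor facial discrimination: the two chair arrays, with the silyloxy group pseudo-equatorial or pseudo-axial on the nascent oxepane, may differ little in energy, or the preference may be reversed. A boat array would give the cis-2,3 oxepane instead. The fallback replaces remote substrate control by 1,3-chirality transfer from a stereogenic allylic carbinol; it sets out from 4 and comes back at 10. K2CO3 in MeOH removes only the acetate of 4 to give the allylic alcohol F1; MnO2 gives the (E)-enal F2; Me2Zn with catalytic (−)-MIB (antipode chosen for the 8S carbinol) gives the secondary allylic alcohol F3; LiOH gives the seco acid F4; Yamaguchi lactonisation gives the 11-methyl macrolactone F5. The same enolisation, silylation and [3,3] shift must now pass through the chair in which the C11 methyl is equatorial, since an axial one would meet the axial C9 methyl, so the face of the allyl unit is fixed by C11 whatever the silyloxy group does, and the (E)-propenyl acid F6 results. Ozonolysis (O3, then Me2S) gives the formyl acid F7, and Wittig methylenation with excess Ph3P=CH2 returns 10.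

Step 24 (ring-closing metathesis). What may go wrong is failure of the ruthenium carbene to engage the 1,1-disubstituted alkene, which is flanked by a quaternary and a branched carbon, with dimerisation or isomerisation of the vinyl carbinol taking over. The fallback closes the seven-membered ring by an aldol instead of metathesis; it sets out from 29 and comes back at 34. LiN(i-Pr)2/Me3SiCl converts 29 into the (Z)-trimethylsilyl enol ether F8. Hydroformylation (Rh(acac)(CO)2, tris(2,4-di-tert-butylphenyl) phosphite, CO/H2, toluene, 60 °C) of the exocyclic methylene should give the linear aldehyde F9, hydrogen being delivered to the ring carbon from the face opposite the quaternary side chain. BF3·OEt2 at −78 °C then effects an intramolecular Mukaiyama aldol to the β-hydroxy ketone 34; this variant leaves the C7 configuration to substrate control, which would have to be checked.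

Step 28 (B-alkyl Suzuki coupling). What may go wrong is slow oxidative addition and transmetalation at the tetrasubstituted triflate flanked by a quaternary carbon, so that protodeboronation, triflate hydrolysis or acetate cleavage by the aqueous base wins. The fallback is a base-free reductive cross-electrophile coupling; it sets out from 20 and comes back at 38. Hydroboration of 20 with 9-BBN and oxidation with NaBO3 gives the primary alcohol F10; I2/PPh3/imidazole gives the primary iodide F11; NiBr2·glyme with 4,4′-di-tert-butyl-2,2′-bipyridine and Zn in DMA couples F11 with triflate 36 to give 38, the free tertiary hydroxyl and the acetate being tolerated.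

**Further compounds**

F1 | step 6 | methyl 2-{[(3S,6E)-3-(tert-butyldimethylsilyloxy)-8-hydroxy-2,6-dimethyloct-6-en-2-yl]oxy}acetate | OC/C=C(\C)CC[C@H](O[Si](C)(C)C(C)(C)C)C(C)(C)OCC(=O)OC
F2 | step 6 | methyl 2-{[(3S,6E)-3-(tert-butyldimethylsilyloxy)-2,6-dimethyl-8-oxooct-6-en-2-yl]oxy}acetate | O=C/C=C(\C)CC[C@H](O[Si](C)(C)C(C)(C)C)C(C)(C)OCC(=O)OC
F3 | step 6 | methyl 2-{[(3S,6E,8S)-3-(tert-butyldimethylsilyloxy)-8-hydroxy-2,6-dimethylnon-6-en-2-yl]oxy}acetate | C[C@H](O)/C=C(\C)CC[C@H](O[Si](C)(C)C(C)(C)C)C(C)(C)OCC(=O)OC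
F4 | step 6 | 2-{[(3S,6E,8S)-3-(tert-butyldimethylsilyloxy)-8-hydroxy-2,6-dimethylnon-6-en-2-yl]oxy}acetic acid | C[C@H](O)/C=C(\C)CC[C@H](O[Si](C)(C)C(C)(C)C)C(C)(C)OCC(=O)O
F5 | step 6 | (6S,9E,11S)-6-(tert-butyldimethylsilyloxy)-5,5,9,11-tetramethyl-1,4-dioxacycloundec-9-en-2-one | C[C@H]1/C=C(\C)CC[C@H](O[Si](C)(C)C(C)(C)C)C(C)(C)OCC(=O)O1
F6 | step 6 | (2S,3R,6S)-6-(tert-butyldimethylsilyloxy)-3,7,7-trimethyl-3-[(1E)-prop-1-en-1-yl]oxepane-2-carboxylic acid | CC(C)(C)[Si](C)(C)O[C@H]1CC[C@](C)(/C=C/C)[C@@H](C(=O)O)OC1(C)C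
F7 | step 6 | (2S,3S,6S)-6-(tert-butyldimethylsilyloxy)-3-formyl-3,7,7-trimethyloxepane-2-carboxylic acid | CC(C)(C)[Si](C)(C)O[C@H]1CC[C@](C)(C=O)[C@@H](C(=O)O)OC1(C)C
F8 | step 24 | (Z)-trimethylsilyl enol ether of 29 | CC[Si](CC)(CC)O[C@]1(C)CC[C@@H](C(C)(C)/C(O[Si](C)(C)C)=C/C)C1=C
F9 | step 24 | 2-[(1R,2R,5R)-2-methyl-2-(triethylsilyloxy)-5-{(Z)-2-methyl-3-(trimethylsilyloxy)pent-3-en-2-yl}cyclopentyl]acetaldehyde (side chains cis) | CC[Si](CC)(CC)O[C@]1(C)CC[C@@H](C(C)(C)/C(O[Si](C)(C)C)=C/C)[C@H]1CC=O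
F10 | step 28 | (3R,5aR,6R,7S,9aR)-7-hydroxy-6-(2-hydroxyethyl)-2,2,5a,7-tetramethyldecahydro-1-benzoxepin-3-yl acetate | CC(=O)O[C@@H]1CC[C@]2(C)[C@@H](CCO)[C@@](C)(O)CC[C@H]2OC1(C)C
F11 | step 28 | (3R,5aR,6R,7S,9aR)-7-hydroxy-6-(2-iodoethyl)-2,2,5a,7-tetramethyldecahydro-1-benzoxepin-3-yl acetate | CC(=O)O[C@@H]1CC[C@]2(C)[C@@H](CCI)[C@@](C)(O)CC[C@H]2OC1(C)C
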